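When a flask stops changing, it is easy to assume the stop measures what the initiator could buy.

| flask | free monomer | initiator | remark | time |
|---|---|---|---|---|
| dawn | 0.15 M | 2.5 mol% | run made earlier |  |
| autumn | 0.60 M | 2.5 mol% | run made earlier |  |
| dusk | 0.30 M | 3.8 mol% | run made earlier |  |
| flask | 0.30 M | 2.5 mol% |  | 2.0 h |

- dawn (time / min: monomer in chains / %, free monomer / %): 15.0: 0.2, 99.5; 30.0: 0.5, 99.7; 40.0: 0.1, 99.1; 60.0: 0.6, 98.9; 80.0: 0, 98.9
- autumn (time / min: monomer in chains / %, free monomer / %): 6.00: 23.5, 76.4; 10.0: 34.5, 64.8; 20.0: 52.4, 47.5; 40.0: 66.0, 33.5; 80.0: 70.7, 28.2
- dusk (time / min: monomer in chains / %, free monomer / %): 15.0: 21.5, 77.4; 30.0: 31.8, 66.9; 40.0: 35.9, 63.1; 60.0: 39.5, 59.0; 80.0: 41.5, 57.2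

(standard deviation of a reading: 0.3 percentage points)

- the average divides the monomer in chains by the number of chains begun, living and dead together
- the earlier runs do not show the number of chains; that part of a forecast is a guess

* average number of monomer units in a chain (chains begun, living or dead) at 2.0 h
* part of the free monomer that has reacted at 2.0 h

Two chemists dispute the flask. The first counts monomer per initiator: the dusk run ended with 10.9 units in chains per initiator, which at the flask's loading predicts c near 27.3%.

The second objects that the autumn run reached 28.3 units per initiator, so that count is not constant. She compares two rates at one moment instead: chains gain monomer in step with the free monomer and shed it at a steady pace. The ratio of gain to loss therefore drifts down as free monomer falls, and the fall stops when it reaches one. The last readings support her, with 0.169 M free monomer in the autumn run and 0.172 M in the dusk run. Their mean, 0.170 M, is my reading of the ceiling, the free monomer at which gain and loss balance, usually called the equilibrium monomer concentration. The dawn run, charged below it, still shows 98.9% free monomer. For the flask, my ceiling puts c near 43.2% once the fall has stopped.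

The forecast takes her side, with c 43% (41% to 45%) and dp 17 (14 to 27), and says of dp: “This is a guess; poor initiator efficiency would raise it.”

The flask gives c 42.6%, which is within the forecast's range, and dp 37.6, which is 2.21 times the forecast's.

    free monomer + initiator → living end + monomer in chains (k = 3.10 /M/min)
    free monomer + living end → monomer in chains + living end, rate k2*[living end]*[free monomer] (k = 8.90 /M/min)
    monomer in chains + living end → free monomer + living end, rate k3*[living end] as long as [monomer in chains] is above zero (k = 1.50 /min)
    initiator → spent initiator A (k = 0.440 /min)
    free monomer + initiator → spent initiator B (k = 2.40 /M/min)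

At 2.0 h the flask's free monomer stands at 1.01 times the ceiling, and monomer in chains is made 1.02 times faster than it is used up. The flask's living ends, 0.00333 M, are fewer than the 0.00750 M of initiator charged, by a factor of 2.25, against the factor of 2.21 between dp and the forecast. The first chemist's loading does count below the flask's charge: c has moved by 4 points at 1.5 mol% initiator. The neighbouring flask with 1 mol% initiator is reckoned against the same ceiling, which puts its stopping c near 43.2%, but at 2.0 h its free monomer is 0.200 M, or 1.17 times the ceiling, and its c is 33.4%.

(All runs were generated by integration with constants of no real substance, noise included.)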